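**Plan** (drimane numbering: ring A = C1–C5 and C10, ring B = C5–C10, C11 = the CH2O carbon on C9)

- Retrosynthesis: cut the C11–O aryl ether (Mitsunobu reaction with isofraxidin). Trace the ring A enone back to a 3-amino-enone (N on C3, O on C1), so that the C10 methyl group (enolate alkylation) and the C1 oxygen (reduction, hydrolysis) are handled separately. Then cut C2–C3 and C4–C5 together.
- Enabling feature: in ring A the C3 carbonyl and the C4 gem-dimethyl carbon form an isobutyronitrile unit (C4 nucleophile, C3 electrophile). C5 and C2 are the β-carbon and the methyl carbon of an acetylcyclohexadiene (ring B). A Michael–Thorpe (4+2) annulation therefore builds ring A in one operation and tags C3 with nitrogen.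
- Forward order: ring B first, by a tethered dienyne [4+2] cycloaddition (lactone); methyllithium turns the lactone carbonyl into the acetyl group (C1, C2); ring A by the annulation; then angular methylation, carbonyl transposition, desilylation and etherification.
- Stereochemistry: C9 comes from the enantioselective rhodium-catalysed [4+2] cycloaddition. C5 (conjugate addition) and C10 (methylation) follow by substrate control anti to the axial C9 CH2OSi group, which gives the trans ring fusion with H-5 cis to C11.

Key step: step 6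

Remark: all atom numbers in the text are drimane numbers of the target (C4 carries the gem-dimethyl group, C10 the angular methyl group, C9 the C11H2O group).
The BINAP enantiomer that gives the (3aS)-lactone in step 3 is chosen by trial.

Step 1
Reactants: 1 (2E)-3-methylpent-2-en-4-yn-1-ol
Product: 2 (2E)-3-methylpenta-2,4-dien-1-ol
Conditions: H2 (1 atm), Pd/CaCO3 poisoned with Pb(OAc)2, quinoline, EtOAc, 0 °C, stopped after 1 equiv H2
Reagents that add atoms: none
Why: Partial hydrogenation of a terminal alkyne over lead-poisoned palladium should stop at the alkene and leave the (E)-trisubstituted alkene untouched, giving the (E)-diene needed for cycloaddition; no stereocentre is formed.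

Step 2
Reactants: 2 (2E)-3-methylpenta-2,4-dien-1-ol; 3 prop-2-ynoic acid
Product: 4 (2E)-3-methylpenta-2,4-dien-1-yl prop-2-ynoate
Conditions: DCC, DMAP (5 mol %), CH2Cl2, −20 → 0 °C
Reagents that add atoms: none
Why: Steglich esterification (carbodiimide activation, acyl transfer by DMAP) should join the allylic alcohol and the acetylenic acid at low temperature, where conjugate addition of DMAP to the propiolate is slow; no stereocentre is formed.

Step 3
Reactants: 4 (2E)-3-methylpenta-2,4-dien-1-yl prop-2-ynoate
Product: 5 (3aS)-4-methyl-3a,6-dihydro-2-benzofuran-1(3H)-one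
Conditions: [Rh(cod)Cl]2 (2.5 mol %), BINAP (6 mol %, the enantiomer that delivers the (3aS)-lactone), AgSbF6 (6 mol %), CF3CH2OH–CH2Cl2 (1:1), 25 °C, 0.02 M
Reagents that add atoms: none
Why: Rhodium-catalysed intramolecular [4+2] cycloaddition of an ester-tethered dienyne (oxidative cyclization on cationic monovalent rhodium, allyl shift, reductive elimination) should apply: the three-atom tether forces the carbonyl-bearing alkyne carbon onto C9, there is no thermal background reaction at 25 °C, and the chiral bisphosphine differentiates the diene faces so that the single new stereocentre C9 is set as (S).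

Step 4
Reactants: 5 (3aS)-4-methyl-3a,6-dihydro-2-benzofuran-1(3H)-one
Product: 6 1-[(6S)-6-(hydroxymethyl)-5-methylcyclohexa-1,4-dien-1-yl]ethan-1-one
Conditions: MeLi (1.05 equiv), THF, −78 °C; then H2O, −78 °C → rt
Reagents that add atoms: methyllithium, [Li]C
Why: Mono-addition of an organolithium to a γ-lactone (nucleophilic acyl addition) should stop at the lithium hemiketalate, which is stable at −78 °C and releases the methyl ketone (C1, C2) and the C11 alcohol only on quench; C9 is not touched.

Step 5
Reactants: 6 1-[(6S)-6-(hydroxymethyl)-5-methylcyclohexa-1,4-dien-1-yl]ethan-1-one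
Product: 7 1-[(6S)-5-methyl-6-({[tri(propan-2-yl)silyl]oxy}methyl)cyclohexa-1,4-dien-1-yl]ethan-1-one
Conditions: TIPSCl, imidazole, DMF, 0 °C → rt
Reagents that add atoms: chlorotri(propan-2-yl)silane, CC(C)[Si](Cl)(C(C)C)C(C)C
Why: Imidazole-promoted silylation of the primary alcohol removes the acidic OH and the hemiketal equilibrium before the strongly basic steps, and the acid-stable silyl ether later survives the enamine hydrolysis; no stereocentre is affected.

Step 6
Reactants: 7 1-[(6S)-5-methyl-6-({[tri(propan-2-yl)silyl]oxy}methyl)cyclohexa-1,4-dien-1-yl]ethan-1-one; 8 2-methylpropanenitrile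
Product: 10 (4aS,8R,8aR)-3-amino-4,4,7-trimethyl-8-({[tri(propan-2-yl)silyl]oxy}methyl)-4a,5,8,8a-tetrahydronaphthalen-1(4H)-one, via lithium enolate of the conjugate adduct 9 (not isolated)
Conditions: 8 (1.2 equiv), LiN(i-Pr)2 (1.15 equiv, commercial solution), THF–DMPU, −78 °C; then 7, −78 → 0 °C; then t-BuOH (0.2 equiv), 50 °C; then H2O
Reagents that add atoms: none
Why: Lithiated isobutyronitrile adds to the enone; carbonyl adducts revert on warming and the conjugate adduct 9 accumulates (C4–C5 bond), the tert-butanol shuttle then moves the enolate from C10 to the methyl carbon C2, which attacks the nitrile carbon (C2–C3 bond), and tautomerization to the conjugated enaminone anion makes the sequence irreversible. The closest known reaction types are the Michael addition of α-cyano carbanions to enones and the base-mediated Thorpe cyclization of 5-oxonitriles to 3-aminocyclohex-2-enones, run here as one domino, the nitrile counterpart of a Michael–Claisen synthesis of cyclohexane-1,3-diones. Ring A closes by 6-exo-dig attack of the enolate carbon C2 (enolate double bond outside the new ring) on the nitrile. C5 is set by approach of the nucleophile anti to the C9 CH2OSi group, which allylic strain with the acetyl group and the C8 methyl group holds pseudoaxial, so that H-5 ends cis to C11; C10 is formed as an epimerizable centre under thermodynamic control and is set again in step 7. The step needs conjugate addition to win over carbonyl addition and over deprotonation at C6 or at the acetyl methyl group, and it needs closure at C3 only: the reversibility of carbonyl addition for a tertiary nitrile anion, DMPU and the low addition temperature serve the first, and the quaternary C4 (no α-hydrogen beside the nitrile), together with the fact that the C10 enolate could only form a four-membered ring, serves the second.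

Step 7
Reactants: 10 (4aS,8R,8aR)-3-amino-4,4,7-trimethyl-8-({[tri(propan-2-yl)silyl]oxy}methyl)-4a,5,8,8a-tetrahydronaphthalen-1(4H)-one
Product: 12 (4aR,8S,8aR)-3-[(tert-butoxycarbonyl)amino]-4,4,7,8a-tetramethyl-8-({[tri(propan-2-yl)silyl]oxy}methyl)-4a,5,8,8a-tetrahydronaphthalen-1(4H)-one, via N-lithio C10-methyl enaminone 11 (not isolated)
Conditions: LiN(i-Pr)2 (2.2 equiv, commercial solution), THF–DMPU, −78 → 0 °C; MeI (1.05 equiv), −78 °C; then Boc2O (1.5 equiv), −78 °C → rt; then H2O
Reagents that add atoms: iodomethane, CI; di-tert-butyl dicarbonate, CC(C)(C)OC(=O)OC(=O)OC(C)(C)C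
Why: Dianion alkylation of a β-enaminone followed by N-acylation should apply: the second deprotonation can only occur at C10 (C4 is quaternary), the C10 carbanion is the most nucleophilic site and should be methylated anti to the C9 CH2OSi group (held pseudoaxial by allylic strain with the enolate oxygen), which gives the trans-fused angular methyl group, and the remaining N-lithio enaminone is capped as the carbamate.

Step 8
Reactants: 12 (4aR,8S,8aR)-3-[(tert-butoxycarbonyl)amino]-4,4,7,8a-tetramethyl-8-({[tri(propan-2-yl)silyl]oxy}methyl)-4a,5,8,8a-tetrahydronaphthalen-1(4H)-one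
Product: 14 (4aR,5S,8aS)-1,1,4a,6-tetramethyl-5-({[tri(propan-2-yl)silyl]oxy}methyl)-4a,5,8,8a-tetrahydronaphthalen-2(1H)-one, via C1 allylic alcohol 13 (not isolated)
Conditions: NaBH4, CeCl3·7H2O, MeOH–THF, −20 → 0 °C; then 1 M HCl, THF, 0 °C
Reagents that add atoms: water, O
Why: Stork–Danheiser-type carbonyl transposition: Luche 1,2-reduction of the N-acylated vinylogous amide should give the C1 allylic alcohol, which dilute acid ionizes with nitrogen assistance and hydrolyses to the C3 ketone with the C1=C2 double bond; the triisopropylsilyl ether survives and no stereocentre of the product is affected.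

Step 9
Reactants: 14 (4aR,5S,8aS)-1,1,4a,6-tetramethyl-5-({[tri(propan-2-yl)silyl]oxy}methyl)-4a,5,8,8a-tetrahydronaphthalen-2(1H)-one
Product: 15 (4aR,5S,8aS)-5-(hydroxymethyl)-1,1,4a,6-tetramethyl-4a,5,8,8a-tetrahydronaphthalen-2(1H)-one
Conditions: HF·pyridine, pyridine, THF, 0 °C → rt
Reagents that add atoms: none
Why: Fluoride-mediated desilylation under buffered, weakly acidic conditions should free the primary alcohol without forming an alkoxide, which could add to the enone at C1 (intramolecular oxa-Michael addition); no stereocentre is affected.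

Step 10
Reactants: 15 (4aR,5S,8aS)-5-(hydroxymethyl)-1,1,4a,6-tetramethyl-4a,5,8,8a-tetrahydronaphthalen-2(1H)-one; 16 7-hydroxy-6,8-dimethoxy-2H-chromen-2-one (isofraxidin)
Product: 17 6,8-dimethoxy-7-{[(1S,4aS,8aR)-2,5,5,8a-tetramethyl-6-oxo-1,4,4a,5,6,8a-hexahydronaphthalen-1-yl]methoxy}-2H-chromen-2-one (the target)
Conditions: PPh3, DIAD, THF, 0 → 40 °C
Reagents that add atoms: none
Why: Mitsunobu etherification: the acidic 7-OH of the coumarin should be alkylated by the alkoxyphosphonium ion of the primary alcohol in an SN2 displacement at the CH2 carbon C11, so no stereocentre is involved and neither the enone nor the coumarin lactone meets a strong base or nucleophile.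

**Compound list**

1 | (2E)-3-methylpent-2-en-4-yn-1-ol | C#C/C(C)=C/CO | starting material
2 | (2E)-3-methylpenta-2,4-dien-1-ol | C=C/C(C)=C/CO | intermediate
3 | prop-2-ynoic acid (propiolic acid) | C#CC(=O)O | starting material
4 | (2E)-3-methylpenta-2,4-dien-1-yl prop-2-ynoate | C=C/C(C)=C/COC(=O)C#C | intermediate
5 | (3aS)-4-methyl-3a,6-dihydro-2-benzofuran-1(3H)-one | O=C1OC[C@H]2C(C)=CCC=C12 | intermediate
6 | 1-[(6S)-6-(hydroxymethyl)-5-methylcyclohexa-1,4-dien-1-yl]ethan-1-one | OC[C@H]1C(C)=CCC=C1C(C)=O | intermediate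
7 | 1-[(6S)-5-methyl-6-({[tri(propan-2-yl)silyl]oxy}methyl)cyclohexa-1,4-dien-1-yl]ethan-1-one | CC(C)[Si](OC[C@H]1C(C)=CCC=C1C(C)=O)(C(C)C)C(C)C | intermediate
8 | 2-methylpropanenitrile (isobutyronitrile) | CC(C)C#N | starting material
9 | lithium 1-[(2R,6S)-2-(2-cyanopropan-2-yl)-5-methyl-6-({[tri(propan-2-yl)silyl]oxy}methyl)cyclohex-4-en-1-ylidene]ethan-1-olate (enolate geometry open) | CC(C)[Si](OC[C@H]1C(C)=CC[C@H](C(C)(C)C#N)C1=C(C)O[Li])(C(C)C)C(C)C | intermediate (not isolated)
10 | (4aS,8R,8aR)-3-amino-4,4,7-trimethyl-8-({[tri(propan-2-yl)silyl]oxy}methyl)-4a,5,8,8a-tetrahydronaphthalen-1(4H)-one (trans-fused C10 epimer shown; this centre is set again in step 7) | CC(C)[Si](OC[C@H]1C(C)=CC[C@@H]2C(C)(C)C(N)=CC(=O)[C@H]21)(C(C)C)C(C)C | intermediate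
11 | N-lithio derivative of (4aR,8S,8aR)-3-amino-4,4,7,8a-tetramethyl-8-({[tri(propan-2-yl)silyl]oxy}methyl)-4a,5,8,8a-tetrahydronaphthalen-1(4H)-one | CC(C)[Si](OC[C@H]1C(C)=CC[C@@H]2C(C)(C)C(N[Li])=CC(=O)[C@]21C)(C(C)C)C(C)C | intermediate (not isolated)
12 | (4aR,8S,8aR)-3-[(tert-butoxycarbonyl)amino]-4,4,7,8a-tetramethyl-8-({[tri(propan-2-yl)silyl]oxy}methyl)-4a,5,8,8a-tetrahydronaphthalen-1(4H)-one | CC(C)[Si](OC[C@H]1C(C)=CC[C@@H]2C(C)(C)C(NC(=O)OC(C)(C)C)=CC(=O)[C@]21C)(C(C)C)C(C)C | intermediate
13 | (1RS,4aR,8S,8aR)-3-[(tert-butoxycarbonyl)amino]-4,4,7,8a-tetramethyl-8-({[tri(propan-2-yl)silyl]oxy}methyl)-1,4,4a,5,8,8a-hexahydronaphthalen-1-ol (both C1 epimers) | CC(C)[Si](OC[C@H]1C(C)=CC[C@@H]2C(C)(C)C(NC(=O)OC(C)(C)C)=CC(O)[C@]21C)(C(C)C)C(C)C | intermediate (not isolated)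
14 | (4aR,5S,8aS)-1,1,4a,6-tetramethyl-5-({[tri(propan-2-yl)silyl]oxy}methyl)-4a,5,8,8a-tetrahydronaphthalen-2(1H)-one | CC(C)[Si](OC[C@H]1C(C)=CC[C@@H]2C(C)(C)C(=O)C=C[C@]21C)(C(C)C)C(C)C | intermediate
15 | (4aR,5S,8aS)-5-(hydroxymethyl)-1,1,4a,6-tetramethyl-4a,5,8,8a-tetrahydronaphthalen-2(1H)-one | OC[C@H]1C(C)=CC[C@@H]2C(C)(C)C(=O)C=C[C@]21C | intermediate
16 | 7-hydroxy-6,8-dimethoxy-2H-chromen-2-one (isofraxidin) | COc1cc2ccc(=O)oc2c(OC)c1O | starting material
17 | 6,8-dimethoxy-7-{[(1S,4aS,8aR)-2,5,5,8a-tetramethyl-6-oxo-1,4,4a,5,6,8a-hexahydronaphthalen-1-yl]methoxy}-2H-chromen-2-one; in drimane numbering (5S,9S,10R) | COc1cc2ccc(=O)oc2c(OC)c1OC[C@H]1C(C)=CC[C@@H]2C(C)(C)C(=O)C=C[C@]21C | target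

**Step count and risks**

Total step count: 10. Longest linear sequence: 10 steps (1 → 17); 3, 8 and 16 enter as purchased compounds.

The three steps most likely to fail:

Step 6 (key step). The basic nitrile anion may remove a proton from C6 (doubly allylic and vinylogous to the ketone) or from the acetyl methyl group instead of adding to C5, and the hindered tertiary nitrile may resist ring closure. The fallback sets out from 7 and 8 and returns at 10. Isobutyronitrile 8 is converted with LiN(i-Pr)2 and TBSCl into N-[tert-butyl(dimethyl)silyl]-2-methylprop-1-en-1-imine F1. F1 is added to 7 in a Lewis-acid-promoted Mukaiyama-type conjugate addition (TiCl4, CH2Cl2, −78 °C), in which no strong base is present; aqueous work-up should give the neutral δ-keto nitrile 2-[(1S,5R)-6-acetyl-4-methyl-5-({[tri(propan-2-yl)silyl]oxy}methyl)cyclohex-3-en-1-yl]-2-methylpropanenitrile F2 (C5 set as before, both C10 epimers). F2 is then closed in a separate Thorpe cyclization (KOt-Bu, t-BuOH, THF, 50 °C) to 10.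

Step 3. Facial discrimination by the chiral rhodium catalyst may be insufficient on the ester tether, or the terminal alkynoate may oligomerize. The fallback sets out from 4 and returns at 6. A thermal intramolecular Diels–Alder reaction (toluene, BHT, 130 °C) should give racemic 4-methyl-3a,6-dihydro-2-benzofuran-1(3H)-one F3. Methyllithium as in step 4 gives racemic 1-[6-(hydroxymethyl)-5-methylcyclohexa-1,4-dien-1-yl]ethan-1-one F4. A lipase-catalysed kinetic resolution (a lipase chosen from a panel for its preference for the (R)-alcohol, vinyl acetate, t-BuOMe, rt) then acylates that enantiomer to [(1R)-2-acetyl-6-methylcyclohexa-2,5-dien-1-yl]methyl acetate F5 and leaves the (S)-alcohol 6.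

Step 7. The second deprotonation at the tertiary ring-fusion carbon may be incomplete, or methylation may occur on nitrogen or syn to C11. The fallback sets out from 10 and returns at 12. Exhaustive acylation (Boc2O, 3 equiv, DMAP, MeCN) should give (4aS,8R,8aR)-3-[bis(tert-butoxycarbonyl)amino]-4,4,7-trimethyl-8-({[tri(propan-2-yl)silyl]oxy}methyl)-4a,5,8,8a-tetrahydronaphthalen-1(4H)-one F6, which has no N–H. One equivalent of LiN(i-Pr)2 then forms only the C10 enolate (Stork–Danheiser-type α′-deprotonation), and MeI gives (4aR,8S,8aR)-3-[bis(tert-butoxycarbonyl)amino]-4,4,7,8a-tetramethyl-8-({[tri(propan-2-yl)silyl]oxy}methyl)-4a,5,8,8a-tetrahydronaphthalen-1(4H)-one F7. Removal of one carbamate group catalysed by Mg(ClO4)2 (MeCN, 50 °C) returns 12.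

Further compounds
F1 | step 6 | N-[tert-butyl(dimethyl)silyl]-2-methylprop-1-en-1-imine | CC(C)=C=N[Si](C)(C)C(C)(C)C
F2 | step 6 | 2-[(1S,5R)-6-acetyl-4-methyl-5-({[tri(propan-2-yl)silyl]oxy}methyl)cyclohex-3-en-1-yl]-2-methylpropanenitrile (both C6 epimers) | CC(C)[Si](OC[C@H]1C(C)=CC[C@H](C(C)(C)C#N)C1C(C)=O)(C(C)C)C(C)C
F3 | step 3 | racemic 4-methyl-3a,6-dihydro-2-benzofuran-1(3H)-one | O=C1OCC2C(C)=CCC=C12
F4 | step 3 | racemic 1-[6-(hydroxymethyl)-5-methylcyclohexa-1,4-dien-1-yl]ethan-1-one | OCC1C(C)=CCC=C1C(C)=O
F5 | step 3 | [(1R)-2-acetyl-6-methylcyclohexa-2,5-dien-1-yl]methyl acetate | CC(=O)OC[C@@H]1C(C)=CCC=C1C(C)=O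
F6 | step 7 | (4aS,8R,8aR)-3-[bis(tert-butoxycarbonyl)amino]-4,4,7-trimethyl-8-({[tri(propan-2-yl)silyl]oxy}methyl)-4a,5,8,8a-tetrahydronaphthalen-1(4H)-one | CC(C)[Si](OC[C@H]1C(C)=CC[C@@H]2C(C)(C)C(N(C(=O)OC(C)(C)C)C(=O)OC(C)(C)C)=CC(=O)[C@H]21)(C(C)C)C(C)C
F7 | step 7 | (4aR,8S,8aR)-3-[bis(tert-butoxycarbonyl)amino]-4,4,7,8a-tetramethyl-8-({[tri(propan-2-yl)silyl]oxy}methyl)-4a,5,8,8a-tetrahydronaphthalen-1(4H)-one | CC(C)[Si](OC[C@H]1C(C)=CC[C@@H]2C(C)(C)C(N(C(=O)OC(C)(C)C)C(=O)OC(C)(C)C)=CC(=O)[C@]21C)(C(C)C)C(C)C
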